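**Assumptions (one line each)**
- The target has no stereocentres, so it is achiral and "single enantiomer" does not apply.
- I read the acyl chain as 30 carbons including the carbonyl, so the target is 4-hydroxyphenethyl (tyrosyl) triacontanoate, C38H68O3.

## Retrosynthetic overview
1. The target is hydrogenated back to the C30 monoene, a tyrosyl triacont-9-enoate.
2. The C9=C10 bond is disconnected by cross-metathesis into tyrosyl 9-decenoate (C10 acid part) and 1-docosene (C22). The C30 chain is therefore built by C=C metathesis on a pre-formed ester, not by esterifying a C30 acid.
3. Tyrosyl 9-decenoate comes from tyrosol and 9-decenoic acid by lipase acylation, which is selective for the aliphatic OH, so the phenol needs no protecting group.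
4. No rings are formed; the only ring is the tyrosol benzene ring, which is carried through unchanged.

## Forward route

**Step 1**
Reactants: 1 (tyrosol, 4-(2-hydroxyethyl)phenol) and 2 (9-decenoic acid)
Product: 3 (tyrosyl dec-9-enoate, 4-hydroxyphenethyl dec-9-enoate)
Conditions: Novozym 435 (immobilised *Candida antarctica* lipase B), 4 Å MS, tert-amyl alcohol, 60 °C, 24 h; filter and concentrate.
Reagents that add atoms: none
Why: Lipase-catalysed esterification acylates only the primary aliphatic alcohol and leaves the phenol untouched, so no protecting groups are needed; no stereocentre is formed.

**Step 2**
Reactants: 3 (tyrosyl dec-9-enoate) and 4 (1-docosene, 3 equiv)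
Product: 5 (tyrosyl triacont-9-enoate, E/Z mixture)
Conditions: Hoveyda–Grubbs II (5 mol%), 1,4-benzoquinone (10 mol%), toluene, 50 °C, N2 sweep or mild vacuum to remove ethylene, 16 h; silica plug, then column.
Reagents that add atoms: none. The C22 unit comes from reactant 4 itself; ethylene is lost.
Why: Type I/type I olefin cross-metathesis is driven toward the cross product by excess 1-docosene and ethylene removal. Benzoquinone suppresses Ru–H alkene isomerisation, which would scramble the chain length. The new C=C geometry is irrelevant because it is hydrogenated next.
Proposed new method: Cross-metathesis of two long-chain, waxy terminal olefins with a free phenol present is beyond standard precedent. The mechanism is standard Ru-carbene metathesis, closest to cross-metathesis of methyl 9-decenoate with long-chain α-olefins, and the free ArOH is assumed tolerated by the Hoveyda-type catalyst. The homodimers (the bis-tyrosyl C16 diester, which re-enters the equilibrium, and C42 alkene) are separable from the phenolic product by chromatography.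

**Step 3**
Reactants: 5 (tyrosyl triacont-9-enoate) and H2
Product: 6 (target, 4-hydroxyphenethyl triacontanoate)
Conditions: H2 (1 atm), 10% Pd/C, THF/EtOAc 1:1, 40 °C, 12 h; hot filtration through Celite, recrystallise from hexane/EtOAc.
Reagents that add atoms: H2 (adds only hydrogen)
Why: Catalytic hydrogenation reduces the isolated C=C, so the E/Z mixture converges to one saturated chain. The aryl ester, phenol and benzylic C–O are not touched under 1 atm of H2 on Pd/C. Step 2 must remove Ru residues first so the Pd/C is not poisoned.

## Checks
- **Target match:** Step 3 gives CH3(CH2)28C(=O)O–CH2CH2–C6H4–4-OH, the same as the target SMILES, with a para-substituted phenol and a primary ester.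
- **Atom balance:**
  - Step 1: C10H18O2 + C8H10O2 → C18H26O3 + H2O.
  - Step 2: C18H26O3 + C22H44 → C38H66O3 + C2H4.
  - Step 3: C38H66O3 + H2 → C38H68O3, the target.
- **Functional groups:** The phenol and ester survive the lipase, metathesis and hydrogenation conditions. CALB in tert-amyl alcohol does not acylate the phenol.
- **Stereochemistry:** There are no stereocentres to set, and the only transient stereochemical element (C=C geometry) is removed in step 3.

## Compound list
1 | tyrosol | OCCc1ccc(O)cc1 | starting material
2 | 9-decenoic acid | C=CCCCCCCCC(=O)O | starting material
3 | tyrosyl dec-9-enoate | C=CCCCCCCCC(=O)OCCc1ccc(O)cc1 | intermediate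
4 | 1-docosene | C=CCCCCCCCCCCCCCCCCCCCC | starting material
5 | tyrosyl triacont-9-enoate (E/Z) | CCCCCCCCCCCCCCCCCCCCC=CCCCCCCCC(=O)OCCc1ccc(O)cc1 | intermediate
6 | 4-hydroxyphenethyl triacontanoate (Basalethanolide B) | CCCCCCCCCCCCCCCCCCCCCCCCCCCCCC(=O)OCCc1ccc(O)cc1 | target

**Total steps:** 3. **Longest linear sequence:** 3.

## Three steps most likely to fail
1. **Step 2 (cross-metathesis).** It may give statistical homodimers, isomerised chain lengths, or a sluggish reaction from waxy-substrate aggregation.
   - Fallback: change the bond construction to a Ni-catalysed alkyl–alkyl Negishi coupling. Couple octadecylzinc bromide with tyrosyl 12-bromododecanoate (phenol as acetate), then hydrolyse the acetate. This builds the C12+C18 = C30 chain with no alkene.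
2. **Step 3 (hydrogenation).** Ru carry-over can poison Pd, and the very lipophilic substrate may be insoluble.
   - Fallback: replace the catalyst with metal-free diimide reduction (TsNHNH2/NaOAc, refluxing THF/DME), or add H2 and base to the crude metathesis mixture so the Ru catalyst is converted to a hydrogenation catalyst.
3. **Step 1 (lipase esterification).** Conversion may stall, or some aryl ester may form.
   - Fallback: change to a protecting-group route. Use 4-(2-hydroxyethyl)phenyl acetate or the TBS ether of tyrosol, acylate with 9-decenoyl chloride and pyridine, then remove the protecting group before or after metathesis (K2CO3/MeOH for acetate; TBAF for TBS).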